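**Conventions and assumptions (remarks on the chemistry)**

- Locants C1–C10 are those of the target skeleton: C1 is the methyl-bearing fusion carbon, C5 the fusion CH, C2–C4 complete the five-membered ring and C6–C10 the seven-membered ring. α is the face of the bicycle that carries the C1 methyl, β the opposite face.
- The catalyst enantiomer in step 9 is assigned from the usual sense of induction of the DOSP dirhodium catalysts with donor/acceptor carbenoids. What the route requires is the (1R,2S)-cyclopropane 12.
- Compounds 1 and 7 are taken as purchased. Reagents that deliver only a small unit (methyl, vinyl, isopropyl, angeloyl) are listed with SMILES at the step where they are used.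
- The configurations of 6, 12 and 13 were checked centre by centre against 22 and are mutually consistent. The carbinol carbon of 1 (R) becomes C2 of 22.

## Structural features

Compound 22 is a trans-fused bicyclo[5.3.0]decane of the daucane type. A cyclopentane (C1–C5) and a cycloheptene (C1, C5–C10, C8=C9) share the C1–C5 bond, C1 being a quaternary, methyl-bearing fusion carbon and C5 a fusion CH. Six stereocentres form one contiguous array: C1 is flanked by the carbinols C2 and C10 and by C5, and C5 lies between the tertiary carbinol C4 (hydroxyl and isopropyl) and the carbinol C6. O2 and O4 are α, while H5, O6, O10 and the isopropyl group are β. The fragile groups are the two angelates, which drift to tiglates under acid, base, nucleophiles or heat (the C10 ester is also allylic), and the tertiary C4 alcohol, which is β to the C6 oxygen. The four oxygens end in three different states and must be told apart. The real difficulty is the quaternary C1 with three stereogenic neighbours and the trans ring fusion. The key step exploits the seven-membered ring: the vicinal pair C1/C10 sits in a ring with a C8=C9 double bond and a C7 methylene, and with a C5=C6 double bond at a lower oxidation level this is a cyclohepta-1,4-diene, the retron of a cis-divinylcyclopropane Cope rearrangement. The C8 methyl is then the reduced form of a diazoacetate ester, O10 is an enol ether oxygen of the diazo partner, and the C4 carbonyl of the diene partner is the handle for the isopropyl group.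

## Logic of the disconnections

**22 ⇒ 21 ⇒ 20.** The O2–Si bond of 21 and then the two acyl C–O bonds at O6 and O10 are cut. The angelates are the most sensitive groups and are therefore put on second to last, with only a neutral desilylation after them. This leads back to triol 20 with a single protected oxygen. The forward acylation must esterify two hindered secondary alcohols without Z-to-E isomerisation and leave the tertiary C4 hydroxyl alone, and the C2 silyl ether must outlast the C10 silyl ether.

**20 ⇒ 19 ⇒ 18 ⇒ 17 ⇒ 16.** The O10–Si bond is cut (19), then the C8 methyl is traced through a chloromethyl (18) and a hydroxymethyl group (17) to a methyl ester (16). The ester is what the key step delivers at C8 and it deactivates the C8=C9 alkene while C5=C6 is functionalised. The demands are selective activation of the primary allylic alcohol beside a secondary and a tertiary one, direct hydride displacement without allylic transposition, and cleavage of one silyl ether beside the other.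

**16 ⇒ 15 ⇒ 14.** The C5–H and C6–O bonds are cut. Both lie on the β face and are syn, which is the signature of hydroboration–oxidation of a C5=C6 alkene. This removes two stereocentres and the trans fusion in one operation. The forward step must attack the face opposite the C1 methyl and leave the conjugated C8=C9 alkene untouched.

**14 ⇒ 13.** The C4–isopropyl bond is cut, giving the C4 enone. The forward step needs 1,2-addition to a hindered, enolisable β-silyloxy ketone from the β face, which the α-methyl on C1 and the α-silyloxy group on C2 both favour.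

**13 ⇒ 12 ⇒ 6 + 11.** C1–C10 is cut and C6–C8 re-formed (retro-Cope), then C7–C8 and C6–C8 are cut (retro-cyclopropanation). This removes the seven-membered ring, the quaternary centre and the C10 carbinol together and leaves a cyclopentenone diene and a vinyldiazoacetate. The forward step must form the cis-divinylcyclopropane with the right absolute configuration and must carry an E enol ether, since that geometry becomes the C10 configuration.

**6 ⇒ 5 ⇒ 4 ⇒ 3 ⇒ 2 ⇒ 1.** The vinyl–ring bond, the C–I bond, the ring–methyl bond and the O–Si bond are cut in turn. The single stereocentre is bought with 1, so no γ-oxidation of a methylcyclopentenone (uncertain regiochemistry) and no resolution are needed. The vinyl group comes from a boron reagent, so no organotin is used. The forward steps must avoid base-induced loss of the β-silyloxy group.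

**11 ⇒ 10 ⇒ 9 ⇒ 8 ⇒ 7.** The diazo group is removed, the C3=C4 enol ether is traced to a conjugated Z-enoate by a proton shift, and the C2=C3 bond is cut to an aldehyde and a phosphonoacetate. Direct enol silylation of a 4-oxobutanoate would be shorter but is expected to favour the Z enol ether. Kinetic deconjugation of the Z-enoate instead sets the E enol ether through allylic strain.

## Other disconnections considered

**Alternative 1:** The cut is C4–C5 of the five-membered ring, leading to A1. In the forward step MgBr2·OEt2 and a tertiary amine would enolise a C6 cycloheptanone reversibly toward C5, and the enolate would add to a side-chain isopropyl ketone to give the magnesium aldolate.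
- In its favour: the tertiary carbinol, the fusion CH and the C6 oxygen arise in one thermodynamically steered ring closure with cheap reagents. No intermolecular isopropyl addition to a hindered ketone is needed, and the C6 ketone would allow a hydroxyl-directed reduction to the 6β alcohol.
- Against it here: the step does nothing for the quaternary C1 and its two carbinol neighbours, which would have to be set earlier on a monocyclic seven-membered ring where control is weak. Enolisation toward C7, retro-aldol and dehydration compete. A1 is saturated at C8–C9, so the alkene would have to be introduced late and regioselectively.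
- Comparison: on the C4–C5–C6 triad this alternative is the better plan, since equilibration and a directed reduction replace the facial selectivity that the hydroboration in step 11 must supply. On the C1/C10 problem and on ring construction it is weaker (one bond and one ring against two bonds, one ring and two stereocentres). The reversible polar mechanism is at least the equal of the chosen one in tolerance. Step economy is expected to be worse because three stereocentres must precede the key step and the alkene must follow it.

**Alternative 2:** The cut is C1–C5, leading to A2. In the forward step BF3·OEt2 would activate a cis-4,5-epoxide in a ten-membered ring and a C10 silyl dienol ether would attack through C1 at C5 with inversion.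
- In its favour: both rings, the quaternary C1, the fusion CH and the retained C4 oxygen come from one stereospecific step, and the C10 enone is a useful handle. In bonds, rings and stereocentres gained per step this alternative is better than the chosen plan, and the endgame after A2 would be at least as short.
- Against it here: it needs a ten-membered ring with a geometrically defined trisubstituted epoxide and dienol ether. The outcome depends on the ring conformation. Lewis-acid opening normally prefers the tertiary C4. Attack through C9 or through oxygen, hydride shifts and loss of the p-methoxybenzyl ether are all conceivable. The C10 ketone would still have to be reduced to the β alcohol next to a quaternary centre.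
- Comparison: structurally it is more convergent. Mechanistically a cationic, conformation-dependent transannular step is harder to predict than a concerted cyclopropanation followed by a boat Cope rearrangement. Overall step economy is unlikely to be better once the medium ring has been made.

**Alternative 3:** The cuts are C6–C7 and C9–C10, leading to A3. In the forward step the dithianes at C6 and C10 on a fully substituted cyclopentane would be lithiated in turn and alkylated twice with 3-chloro-2-(chloromethyl)prop-1-ene.
- In its favour: it uses robust umpolung chemistry with no diazo compound and no chiral rhodium catalyst, so on reagent cost and hazard it is the better plan. All four cyclopentane stereocentres are set on a small ring. It forms two skeletal bonds and one ring, which equals the chosen step. Both carbinols end as the same ester, so they need not be differentiated.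
- Against it here: no stereocentre is created. The dithiane on the carbon next to quaternary C1 is hard to deprotonate and alkylate, and the second alkylation closes a seven-membered ring between hindered partners. Silyl migration from O4 or O2 to the carbanion is a risk. Two thioacetal hydrolyses, two diastereoselective ketone reductions and a regioselective shift of the exocyclic alkene to C8=C9 would follow.
- Comparison: equal in bonds and ring formed, weaker in stereocentres (none against two), strongly basic and stepwise against catalytic and pericyclic, and longer after the key step because of the extra deprotection, reduction and isomerisation steps.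

Key step: step 9

## Route

Step 1
Reactants: 1 (R)-4-hydroxycyclopent-2-en-1-one
Product: 2 (R)-4-(tert-butyldiphenylsilyloxy)cyclopent-2-en-1-one
Conditions: TBDPSCl, imidazole, CH2Cl2, 0 °C to rt
Reagents that add atoms: tert-butyl(chloro)diphenylsilane, CC(C)(C)[Si](Cl)(c1ccccc1)c1ccccc1
Why: Standard silylation of a secondary alcohol under weakly basic conditions that should not trigger elimination; the bulky, acid-stable silyl group later shields the α face and survives cleavage of the C10 silyl ether.

Step 2
Reactants: 2 (R)-4-(tert-butyldiphenylsilyloxy)cyclopent-2-en-1-one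
Product: 3 (3R,4R)-4-(tert-butyldiphenylsilyloxy)-3-methyl-1-(trimethylsilyloxy)cyclopent-1-ene
Conditions: Me2CuLi (from MeLi and CuI), TMSCl, Et3N, THF, −78 °C
Reagents that add atoms: lithium dimethylcuprate, [Li+].C[Cu-]C; chlorotrimethylsilane, C[Si](C)(C)Cl
Why: Conjugate addition of a lithium dialkylcuprate with in situ O-silylation of the enolate; the methyl group should enter anti to the silyloxy group (this centre is removed in step 3), and the enolate cannot expel the silyloxy group because it is not β to the enolate carbon.

Step 3
Reactants: 3 (3R,4R)-4-(tert-butyldiphenylsilyloxy)-3-methyl-1-(trimethylsilyloxy)cyclopent-1-ene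
Product: 4 (R)-4-(tert-butyldiphenylsilyloxy)-3-methylcyclopent-2-en-1-one
Conditions: Pd(OAc)2 (cat.), O2 (1 atm), DMSO, rt
Reagents that add atoms: none
Why: Saegusa–Ito oxidation: the divalent palladium enolate formed at the former α-carbon can only lose the hydrogen on the methyl-bearing carbon, so the enone double bond returns regiospecifically with the methyl group on the β-carbon and the carbinol centre untouched.

Step 4
Reactants: 4 (R)-4-(tert-butyldiphenylsilyloxy)-3-methylcyclopent-2-en-1-one
Product: 5 (R)-4-(tert-butyldiphenylsilyloxy)-2-iodo-3-methylcyclopent-2-en-1-one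
Conditions: I2, pyridine, CH2Cl2, 0 °C to rt
Reagents that add atoms: iodine, [I][I]
Why: α-Iodination of an enone by reversible conjugate addition of pyridine, iodination of the resulting enolate and elimination; the sequence is established for β-methyl cycloalkenones and is non-basic enough to keep the silyloxy group.

Step 5
Reactants: 5 (R)-4-(tert-butyldiphenylsilyloxy)-2-iodo-3-methylcyclopent-2-en-1-one
Product: 6 (R)-4-(tert-butyldiphenylsilyloxy)-3-methyl-2-vinylcyclopent-2-en-1-one
Conditions: CH2=CHBpin, PdCl2(dppf) (cat.), Cs2CO3, THF/H2O, rt to 40 °C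
Reagents that add atoms: vinylboronic acid pinacol ester, C=CB1OC(C)(C)C(C)(C)O1
Why: Suzuki–Miyaura coupling; α-iodoenones undergo oxidative addition to zerovalent palladium readily, so the coupling should run near room temperature where the β-silyloxy ketone tolerates carbonate, and no organotin reagent is needed; the 3-methyl group should slow Diels–Alder dimerisation of the diene, which is nevertheless used promptly.

Step 6
Reactants: 7 (tert-butyldimethylsilyloxy)acetaldehyde
Product: 8 methyl (Z)-4-(tert-butyldimethylsilyloxy)but-2-enoate
Conditions: (CF3CH2O)2P(O)CH2CO2Me, KHMDS, 18-crown-6, THF, −78 °C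
Reagents that add atoms: methyl bis(2,2,2-trifluoroethyl)phosphonoacetate, COC(=O)CP(=O)(OCC(F)(F)F)OCC(F)(F)F
Why: Still–Gennari olefination; the electron-poor phosphonate and the dissociated potassium base make elimination faster than equilibration, so the Z-enoate should predominate, and the Z geometry is what the next step converts into the E enol ether.

Step 7
Reactants: 8 methyl (Z)-4-(tert-butyldimethylsilyloxy)but-2-enoate
Product: 10 methyl (E)-4-(tert-butyldimethylsilyloxy)but-3-enoate, via lithium dienolate 9 (not isolated)
Conditions: LDA, DMPU, THF, −78 °C; then AcOH, −78 °C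
Reagents that add atoms: none
Why: Kinetic deconjugation of an enoate: γ-deprotonation of the Z-enoate must place the silyloxy group away from the cis ester to avoid A(1,3) strain, which gives the (3E)-dienolate, and kinetic protonation at the α-carbon keeps that geometry in the β,γ-unsaturated ester.

Step 8
Reactants: 10 methyl (E)-4-(tert-butyldimethylsilyloxy)but-3-enoate
Product: 11 methyl (E)-4-(tert-butyldimethylsilyloxy)-2-diazobut-3-enoate
Conditions: p-ABSA, DBU, MeCN, 0 °C to rt
Reagents that add atoms: 4-acetamidobenzenesulfonyl azide, CC(=O)Nc1ccc(cc1)S(=O)(=O)N=[N+]=[N-]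
Why: Regitz-type diazo transfer to the α-carbon of a β,γ-unsaturated ester, the usual entry to vinyldiazoacetates; the enol ether double bond is not involved, so its E geometry should be retained; the product is kept cold and used soon because vinyldiazo compounds can cyclise to pyrazoles.

Step 9
Reactants: 6 (R)-4-(tert-butyldiphenylsilyloxy)-3-methyl-2-vinylcyclopent-2-en-1-one; 11 methyl (E)-4-(tert-butyldimethylsilyloxy)-2-diazobut-3-enoate
Product: 13 methyl 10β-(tert-butyldimethylsilyloxy)-2α-(tert-butyldiphenylsilyloxy)-1α-methyl-4-oxobicyclo[5.3.0]deca-5,8-diene-8-carboxylate, via cis-divinylcyclopropane 12 (not isolated)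
Conditions: Rh2(S-DOSP)4 (1 mol%), hexanes, −40 °C to rt, slow addition of 11 (1.5 equiv); then PhMe, 110 °C
Reagents that add atoms: none
Why: Rh2(S-DOSP)4 extrudes N2 from 11 to give a donor/acceptor vinylcarbenoid at C8 that adds in a concerted, asynchronous [2+1] manner to the monosubstituted vinyl group of 6 (three-membered ring closure, bonds C7–C8 and C6–C8), with the siloxyvinyl donor cis to the cyclopentenyl group as is general for such carbenoids. Heating then takes the cis-divinylcyclopropane 12 through a boat [3,3]-sigmatropic (Cope) transition state that forms C1–C10, breaks C6–C8 and closes the seven-membered ring; overall this is a formal (4+3) cycloaddition of the known rhodium-catalysed tandem cyclopropanation/Cope type between vinyldiazoacetates and 1,3-dienes. C1 is set by the face of the cyclopentene over which the C8 arm lies, which the (1R,2S) configuration of 12 fixes as the β face, anti to the α-silyloxy group on C2, so catalyst and substrate preferences should coincide. C10 is set relative to C1 by the E enol ether: in the boat the silyloxy group on C10 and ring carbon C2 on C1 both point outward and end cis, so O10 is trans to the C1 methyl. The step needs site selectivity for the vinyl group over the tetrasubstituted enone alkene (sterics and electron demand), cis selectivity in the cyclopropanation (inherent to donor/acceptor carbenoids), enantioface selection (chiral catalyst, hydrocarbon solvent, slow addition) and rearrangement faster than thermal epimerisation (the C1 methyl is the only inward group, so moderate heating should suffice). The ketone is untouched and appears in 13 as the C4 enone needed next.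

Step 10
Reactants: 13 methyl 10β-(tert-butyldimethylsilyloxy)-2α-(tert-butyldiphenylsilyloxy)-1α-methyl-4-oxobicyclo[5.3.0]deca-5,8-diene-8-carboxylate
Product: 14 methyl 10β-(tert-butyldimethylsilyloxy)-2α-(tert-butyldiphenylsilyloxy)-4α-hydroxy-4β-isopropyl-1α-methylbicyclo[5.3.0]deca-5,8-diene-8-carboxylate
Conditions: i-PrMgCl, CeCl3, THF, −78 °C; aq. NH4Cl
Reagents that add atoms: isopropylmagnesium chloride, CC(C)[Mg]Cl
Why: Organocerium 1,2-addition: the weakly basic, oxophilic reagent should add to the enone carbonyl faster than it enolises C3 (which would expel the C2 silyloxy group), reduces the ketone by hydride transfer or attacks the ester; the pseudoaxial α-methyl on C1 and the α-silyloxy group on C2 direct the nucleophile to the β face, giving the 4α-alcohol.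

Step 11
Reactants: 14 methyl 10β-(tert-butyldimethylsilyloxy)-2α-(tert-butyldiphenylsilyloxy)-4α-hydroxy-4β-isopropyl-1α-methylbicyclo[5.3.0]deca-5,8-diene-8-carboxylate
Product: 16 methyl 10β-(tert-butyldimethylsilyloxy)-2α-(tert-butyldiphenylsilyloxy)-4α,6β-dihydroxy-4β-isopropyl-1α-methyl-5βH-bicyclo[5.3.0]dec-8-ene-8-carboxylate, via C6 alkylborane 15 (not isolated)
Conditions: BH3·THF, THF, 0 °C to rt; then NaBO3·4H2O, THF/H2O, rt
Reagents that add atoms: borane–tetrahydrofuran (boron of 15), B.C1CCOC1; sodium perborate (oxygen on C6), [Na+].[O-]OB=O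
Why: Hydroboration–oxidation: boron goes to the less substituted C6 and hydrogen to C5 in a syn addition that should come from the β face, anti to the C1 methyl and to the C4 oxygen (present as its borinate), as in related angular-methyl systems; oxidation proceeds with retention, giving H5 and O6 both β (trans fusion), while the ester-conjugated C8=C9 alkene reacts much more slowly and perborate spares the ester.

Step 12
Reactants: 16 methyl 10β-(tert-butyldimethylsilyloxy)-2α-(tert-butyldiphenylsilyloxy)-4α,6β-dihydroxy-4β-isopropyl-1α-methyl-5βH-bicyclo[5.3.0]dec-8-ene-8-carboxylate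
Product: 17 10β-(tert-butyldimethylsilyloxy)-2α-(tert-butyldiphenylsilyloxy)-8-(hydroxymethyl)-4β-isopropyl-1α-methyl-5βH-bicyclo[5.3.0]dec-8-ene-4α,6β-diol
Conditions: i-Bu2AlH (excess), CH2Cl2, −78 to 0 °C; Rochelle salt
Reagents that add atoms: none
Why: 1,2-Reduction of an α,β-unsaturated ester to the allylic alcohol by an aluminium hydride; the free hydroxyls only consume extra hydride and the silyl ethers are inert.

Step 13
Reactants: 17 10β-(tert-butyldimethylsilyloxy)-2α-(tert-butyldiphenylsilyloxy)-8-(hydroxymethyl)-4β-isopropyl-1α-methyl-5βH-bicyclo[5.3.0]dec-8-ene-4α,6β-diol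
Product: 18 10β-(tert-butyldimethylsilyloxy)-2α-(tert-butyldiphenylsilyloxy)-8-(chloromethyl)-4β-isopropyl-1α-methyl-5βH-bicyclo[5.3.0]dec-8-ene-4α,6β-diol
Conditions: NCS, Me2S, CH2Cl2, −20 to 0 °C
Reagents that add atoms: N-chlorosuccinimide, O=C1CCC(=O)N1Cl
Why: Corey–Kim-type chlorination without added base: only the allylic alkoxysulfonium ion is displaced by chloride, whereas the saturated secondary and tertiary alcohols should return unchanged on work-up, so the primary allylic position is activated selectively.

Step 14
Reactants: 18 10β-(tert-butyldimethylsilyloxy)-2α-(tert-butyldiphenylsilyloxy)-8-(chloromethyl)-4β-isopropyl-1α-methyl-5βH-bicyclo[5.3.0]dec-8-ene-4α,6β-diol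
Product: 19 10β-(tert-butyldimethylsilyloxy)-2α-(tert-butyldiphenylsilyloxy)-4β-isopropyl-1α,8-dimethyl-5βH-bicyclo[5.3.0]dec-8-ene-4α,6β-diol
Conditions: LiEt3BH, THF, 0 °C to rt
Reagents that add atoms: none
Why: SN2 displacement of a primary allylic chloride by a trialkylborohydride; direct attack at the unhindered CH2 should win over SN2′ attack at C9, which is shielded by C10 and the quaternary C1, so the C8=C9 alkene stays in place and C8 carries its methyl group.

Step 15
Reactants: 19 10β-(tert-butyldimethylsilyloxy)-2α-(tert-butyldiphenylsilyloxy)-4β-isopropyl-1α,8-dimethyl-5βH-bicyclo[5.3.0]dec-8-ene-4α,6β-diol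
Product: 20 2α-(tert-butyldiphenylsilyloxy)-4β-isopropyl-1α,8-dimethyl-5βH-bicyclo[5.3.0]dec-8-ene-4α,6β,10β-triol
Conditions: HF·pyridine, pyridine, THF, 0 °C to rt
Reagents that add atoms: none
Why: Silyl ether cleavage under buffered acidic fluoride, where a tert-butyldimethylsilyl ether is cleaved far faster than a tert-butyldiphenylsilyl ether; the pyridine buffer should prevent ionisation of the allylic C10 and tertiary C4 alcohols.

Step 16
Reactants: 20 2α-(tert-butyldiphenylsilyloxy)-4β-isopropyl-1α,8-dimethyl-5βH-bicyclo[5.3.0]dec-8-ene-4α,6β,10β-triol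
Product: 21 2α-(tert-butyldiphenylsilyloxy)-4α-hydroxy-4β-isopropyl-1α,8-dimethyl-5βH-bicyclo[5.3.0]dec-8-ene-6β,10β-diyl bis[(Z)-2-methylbut-2-enoate]
Conditions: angelic acid, 2,4,6-Cl3C6H2COCl, Et3N, PhMe, rt; then 20, 80 °C
Reagents that add atoms: angelic acid, C/C=C(/C)C(=O)O
Why: Yamaguchi-type esterification through the preformed mixed anhydride without a nucleophilic catalyst, the conditions under which angelates are formed with least Z-to-E isomerisation; both secondary alcohols should be acylated while the hindered tertiary C4 hydroxyl stays free.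

Step 17
Reactants: 21 2α-(tert-butyldiphenylsilyloxy)-4α-hydroxy-4β-isopropyl-1α,8-dimethyl-5βH-bicyclo[5.3.0]dec-8-ene-6β,10β-diyl bis[(Z)-2-methylbut-2-enoate]
Product: 22 (1R,2R,4R,5S,6S,10R)-2,4-dihydroxy-4-isopropyl-1,8-dimethylbicyclo[5.3.0]dec-8-ene-6,10-diyl bis[(Z)-2-methylbut-2-enoate]
Conditions: TBAF, AcOH, THF, rt to 40 °C
Reagents that add atoms: none
Why: Fluoride-mediated cleavage of the remaining silyl ether, buffered with acetic acid so that no free alkoxide is present to cleave, migrate or isomerise the angelates; O2 is anti to C10 across C1–C2, which makes acyl migration geometrically unfavourable.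

## Compound list

1 | (R)-4-hydroxycyclopent-2-en-1-one | O=C1C=C[C@H](O)C1 | starting material
2 | (R)-4-(tert-butyldiphenylsilyloxy)cyclopent-2-en-1-one | O=C1C=C[C@H](O[Si](c2ccccc2)(c2ccccc2)C(C)(C)C)C1 | intermediate
3 | (3R,4R)-4-(tert-butyldiphenylsilyloxy)-3-methyl-1-(trimethylsilyloxy)cyclopent-1-ene (methyl trans to the silyloxy group) | C[Si](C)(C)OC1=C[C@@H](C)[C@H](O[Si](c2ccccc2)(c2ccccc2)C(C)(C)C)C1 | intermediate
4 | (R)-4-(tert-butyldiphenylsilyloxy)-3-methylcyclopent-2-en-1-one | O=C1C=C(C)[C@H](O[Si](c2ccccc2)(c2ccccc2)C(C)(C)C)C1 | intermediate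
5 | (R)-4-(tert-butyldiphenylsilyloxy)-2-iodo-3-methylcyclopent-2-en-1-one | O=C1C(I)=C(C)[C@H](O[Si](c2ccccc2)(c2ccccc2)C(C)(C)C)C1 | intermediate
6 | (R)-4-(tert-butyldiphenylsilyloxy)-3-methyl-2-vinylcyclopent-2-en-1-one | C=CC1=C(C)[C@H](O[Si](c2ccccc2)(c2ccccc2)C(C)(C)C)CC1=O | intermediate (precursor of the key step)
7 | (tert-butyldimethylsilyloxy)acetaldehyde | O=CCO[Si](C)(C)C(C)(C)C | starting material
8 | methyl (Z)-4-(tert-butyldimethylsilyloxy)but-2-enoate | COC(=O)/C=C\CO[Si](C)(C)C(C)(C)C | intermediate
9 | lithium (3E)-4-(tert-butyldimethylsilyloxy)-1-methoxybuta-1,3-dien-1-olate | [Li+].COC([O-])=C/C=C/O[Si](C)(C)C(C)(C)C | intermediate (not isolated)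
10 | methyl (E)-4-(tert-butyldimethylsilyloxy)but-3-enoate | COC(=O)C/C=C/O[Si](C)(C)C(C)(C)C | intermediate
11 | methyl (E)-4-(tert-butyldimethylsilyloxy)-2-diazobut-3-enoate | COC(=O)C(=[N+]=[N-])/C=C/O[Si](C)(C)C(C)(C)C | intermediate (precursor of the key step)
12 | methyl (1R,2S)-1-[(E)-2-(tert-butyldimethylsilyloxy)ethenyl]-2-[(3R)-3-(tert-butyldiphenylsilyloxy)-2-methyl-5-oxocyclopent-1-en-1-yl]cyclopropane-1-carboxylate | COC(=O)[C@]1(/C=C/O[Si](C)(C)C(C)(C)C)C[C@H]1C2=C(C)[C@H](O[Si](c3ccccc3)(c3ccccc3)C(C)(C)C)CC2=O | intermediate (not isolated)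
13 | methyl 10β-(tert-butyldimethylsilyloxy)-2α-(tert-butyldiphenylsilyloxy)-1α-methyl-4-oxobicyclo[5.3.0]deca-5,8-diene-8-carboxylate | COC(=O)C1=C[C@@H](O[Si](C)(C)C(C)(C)C)[C@@]2(C)[C@H](O[Si](c3ccccc3)(c3ccccc3)C(C)(C)C)CC(=O)C2=CC1 | intermediate (product of the key step)
14 | methyl 10β-(tert-butyldimethylsilyloxy)-2α-(tert-butyldiphenylsilyloxy)-4α-hydroxy-4β-isopropyl-1α-methylbicyclo[5.3.0]deca-5,8-diene-8-carboxylate | COC(=O)C1=C[C@@H](O[Si](C)(C)C(C)(C)C)[C@@]2(C)[C@H](O[Si](c3ccccc3)(c3ccccc3)C(C)(C)C)C[C@@](O)(C(C)C)C2=CC1 | intermediate
15 | 6β-dihydroboryl adduct of 14 with the C4 oxygen as its dihydroborinate (5βH) | COC(=O)C1=C[C@@H](O[Si](C)(C)C(C)(C)C)[C@@]2(C)[C@H](O[Si](c3ccccc3)(c3ccccc3)C(C)(C)C)C[C@@](OB)(C(C)C)[C@@H]2[C@@H](B)C1 | intermediate (not isolated)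
16 | methyl 10β-(tert-butyldimethylsilyloxy)-2α-(tert-butyldiphenylsilyloxy)-4α,6β-dihydroxy-4β-isopropyl-1α-methyl-5βH-bicyclo[5.3.0]dec-8-ene-8-carboxylate | COC(=O)C1=C[C@@H](O[Si](C)(C)C(C)(C)C)[C@@]2(C)[C@H](O[Si](c3ccccc3)(c3ccccc3)C(C)(C)C)C[C@@](O)(C(C)C)[C@@H]2[C@@H](O)C1 | intermediate
17 | 10β-(tert-butyldimethylsilyloxy)-2α-(tert-butyldiphenylsilyloxy)-8-(hydroxymethyl)-4β-isopropyl-1α-methyl-5βH-bicyclo[5.3.0]dec-8-ene-4α,6β-diol | OCC1=C[C@@H](O[Si](C)(C)C(C)(C)C)[C@@]2(C)[C@H](O[Si](c3ccccc3)(c3ccccc3)C(C)(C)C)C[C@@](O)(C(C)C)[C@@H]2[C@@H](O)C1 | intermediate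
18 | 10β-(tert-butyldimethylsilyloxy)-2α-(tert-butyldiphenylsilyloxy)-8-(chloromethyl)-4β-isopropyl-1α-methyl-5βH-bicyclo[5.3.0]dec-8-ene-4α,6β-diol | ClCC1=C[C@@H](O[Si](C)(C)C(C)(C)C)[C@@]2(C)[C@H](O[Si](c3ccccc3)(c3ccccc3)C(C)(C)C)C[C@@](O)(C(C)C)[C@@H]2[C@@H](O)C1 | intermediate
19 | 10β-(tert-butyldimethylsilyloxy)-2α-(tert-butyldiphenylsilyloxy)-4β-isopropyl-1α,8-dimethyl-5βH-bicyclo[5.3.0]dec-8-ene-4α,6β-diol | CC1=C[C@@H](O[Si](C)(C)C(C)(C)C)[C@@]2(C)[C@H](O[Si](c3ccccc3)(c3ccccc3)C(C)(C)C)C[C@@](O)(C(C)C)[C@@H]2[C@@H](O)C1 | intermediate
20 | 2α-(tert-butyldiphenylsilyloxy)-4β-isopropyl-1α,8-dimethyl-5βH-bicyclo[5.3.0]dec-8-ene-4α,6β,10β-triol | CC1=C[C@@H](O)[C@@]2(C)[C@H](O[Si](c3ccccc3)(c3ccccc3)C(C)(C)C)C[C@@](O)(C(C)C)[C@@H]2[C@@H](O)C1 | intermediate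
21 | 2α-(tert-butyldiphenylsilyloxy)-4α-hydroxy-4β-isopropyl-1α,8-dimethyl-5βH-bicyclo[5.3.0]dec-8-ene-6β,10β-diyl bis[(Z)-2-methylbut-2-enoate] | CC1=C[C@@H](OC(=O)/C(C)=C\C)[C@@]2(C)[C@H](O[Si](c3ccccc3)(c3ccccc3)C(C)(C)C)C[C@@](O)(C(C)C)[C@@H]2[C@@H](OC(=O)/C(C)=C\C)C1 | intermediate
22 | (1R,2R,4R,5S,6S,10R)-2,4-dihydroxy-4-isopropyl-1,8-dimethylbicyclo[5.3.0]dec-8-ene-6,10-diyl bis[(Z)-2-methylbut-2-enoate] (CNP0249167.2; locants as defined above) | C/C=C(/C)C(=O)O[C@H]1CC(C)=C[C@@H](OC(=O)/C(C)=C\C)[C@@]2(C)[C@H](O)C[C@@](O)(C(C)C)[C@H]12 | target

## Step count and least certain steps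

Total step count: 17. Longest linear sequence: 14 steps (steps 1–5 and 9–17). The diazo ester branch (steps 6–8) joins at step 9.

**Step 9 (key step).**
- What may go wrong: the vinyl group of 6 sits on an acyl-substituted diene and the carbenoid from 11 is strongly donor-stabilised, so cyclopropanation may be slower than carbenoid self-reaction or pyrazole formation from 11. The Cope rearrangement, retarded by the inward C1 methyl, may be slower than thermal epimerisation of the cyclopropane. Enantioface selection may be incomplete.
- Fallback (from 6, back at 13): the diene is made electron-rich before the annulation. Luche reduction of 6 (NaBH4, CeCl3·7H2O, MeOH, −78 °C; hydride anti to the silyloxy group) should give the cis-dienol F1. Silylation (TESCl, imidazole) gives the triethylsilyl ether F2. The same rhodium-catalysed reaction with 11 then passes through the cis-divinylcyclopropane F3 to the bicyclic C4 silyl ether F4, with both α-oxygen groups now directing the new bond to the β face. Selective methanolysis of the triethylsilyl ether (PPTS, MeOH) gives the C4 allylic alcohol F5, and MnO2 oxidation returns the enone 13.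

**Step 11.**
- What may go wrong: facial selectivity may be poor, because the β-isopropyl group on C4 opposes the bias from the α-methyl on C1. Borane may also attack the conjugated ester when the hindered C5=C6 alkene reacts slowly.
- Fallback (from 14, back at 16): an added blocking group replaces reliance on the inherent bias. Silylation of the tertiary hydroxyl (TMSOTf, 2,6-lutidine) gives the C4 trimethylsilyl ether F6, in which the α face of C5=C6 is flanked by two bulky groups. Hydroboration gives the C6 alkylborane F7, and perborate oxidation gives the 6β-alcohol F8. Mild methanolysis (citric acid, MeOH) removes the trimethylsilyl group and gives 16.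

**Step 16.**
- What may go wrong: angelate may isomerise to tiglate during activation, or acylation of the neopentylic, allylic C10 hydroxyl may be incomplete at a temperature the Z esters tolerate.
- Fallback (from 20, back at 21): the Z double bonds are built after acylation. Esterification of 20 with 2-[bis(2,2,2-trifluoroethoxy)phosphoryl]propanoic acid (DIC, DMAP cat.; acylation through the phosphonoketene suits hindered alcohols) gives the bis(phosphonopropionate) F9, a mixture at the phosphonate-bearing carbons. A double Still–Gennari olefination with acetaldehyde (KHMDS, 18-crown-6, THF, −78 °C) should then give the Z-trisubstituted esters of 21.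

**Step 15.**
- What may go wrong: both silyl ethers are hindered secondary ethers, so discrimination may be lost on long exposure. Acid-promoted ionisation at the allylic C10 position is also possible.
- Fallback (from 19, back at 22): the only cis-1,3-diol of the molecule is used instead of silyl discrimination. Global desilylation (TBAF, THF, 50 °C) gives the tetraol F10. Phenylboronic acid (PhMe, MgSO4) should bridge the cis-disposed O2 and O4 as the cyclic phenylboronate F11. Yamaguchi-type bis-angeloylation as in step 16 gives the bis-angelate boronate F12, and transesterification with pinacol releases 22. This replaces steps 15–17.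

**Step 7.**
- What may go wrong: the amide base may add in conjugate fashion, the E geometry may erode, or the β,γ-unsaturated ester may reconjugate during handling.
- Fallback (from 7, back at 11): the diazo group is introduced before the enol ether is formed. DBU-catalysed addition of methyl diazoacetate to 7 gives the β-hydroxy diazo ester F13 (racemic; the carbinol centre is lost next). Dehydration (POCl3, Et3N, CH2Cl2, 0 °C) should favour the E enol ether of 11, since the Z isomer suffers A(1,3) strain with the diazo ester. This replaces steps 6–8.

## Further compounds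

F1 | step 9 | (1S,4R)-4-(tert-butyldiphenylsilyloxy)-3-methyl-2-vinylcyclopent-2-en-1-ol (cis) | C=CC1=C(C)[C@H](O[Si](c2ccccc2)(c2ccccc2)C(C)(C)C)C[C@@H]1O
F2 | step 9 | triethylsilyl ether of F1 | C=CC1=C(C)[C@H](O[Si](c2ccccc2)(c2ccccc2)C(C)(C)C)C[C@@H]1O[Si](CC)(CC)CC
F3 | step 9 | cis-divinylcyclopropane from F2 and 11 (not isolated) | COC(=O)[C@]1(/C=C/O[Si](C)(C)C(C)(C)C)C[C@H]1C2=C(C)[C@H](O[Si](c3ccccc3)(c3ccccc3)C(C)(C)C)C[C@@H]2O[Si](CC)(CC)CC
F4 | step 9 | methyl 10β-(tert-butyldimethylsilyloxy)-2α-(tert-butyldiphenylsilyloxy)-1α-methyl-4α-(triethylsilyloxy)bicyclo[5.3.0]deca-5,8-diene-8-carboxylate | COC(=O)C1=C[C@@H](O[Si](C)(C)C(C)(C)C)[C@@]2(C)[C@H](O[Si](c3ccccc3)(c3ccccc3)C(C)(C)C)C[C@H](O[Si](CC)(CC)CC)C2=CC1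
F5 | step 9 | methyl 10β-(tert-butyldimethylsilyloxy)-2α-(tert-butyldiphenylsilyloxy)-4α-hydroxy-1α-methylbicyclo[5.3.0]deca-5,8-diene-8-carboxylate | COC(=O)C1=C[C@@H](O[Si](C)(C)C(C)(C)C)[C@@]2(C)[C@H](O[Si](c3ccccc3)(c3ccccc3)C(C)(C)C)C[C@H](O)C2=CC1
F6 | step 11 | C4 trimethylsilyl ether of 14 | COC(=O)C1=C[C@@H](O[Si](C)(C)C(C)(C)C)[C@@]2(C)[C@H](O[Si](c3ccccc3)(c3ccccc3)C(C)(C)C)C[C@@](O[Si](C)(C)C)(C(C)C)C2=CC1
F7 | step 11 | 6β-dihydroboryl adduct of F6 (5βH; not isolated) | COC(=O)C1=C[C@@H](O[Si](C)(C)C(C)(C)C)[C@@]2(C)[C@H](O[Si](c3ccccc3)(c3ccccc3)C(C)(C)C)C[C@@](O[Si](C)(C)C)(C(C)C)[C@@H]2[C@@H](B)C1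
F8 | step 11 | C4 trimethylsilyl ether of 16 | COC(=O)C1=C[C@@H](O[Si](C)(C)C(C)(C)C)[C@@]2(C)[C@H](O[Si](c3ccccc3)(c3ccccc3)C(C)(C)C)C[C@@](O[Si](C)(C)C)(C(C)C)[C@@H]2[C@@H](O)C1
F9 | step 16 | 6β,10β-bis{2-[bis(2,2,2-trifluoroethoxy)phosphoryl]propanoate} of 20 (mixture at the phosphonate-bearing carbons) | CC1=C[C@@H](OC(=O)C(C)P(=O)(OCC(F)(F)F)OCC(F)(F)F)[C@@]2(C)[C@H](O[Si](c3ccccc3)(c3ccccc3)C(C)(C)C)C[C@@](O)(C(C)C)[C@@H]2[C@@H](OC(=O)C(C)P(=O)(OCC(F)(F)F)OCC(F)(F)F)C1
F10 | step 15 | 4β-isopropyl-1α,8-dimethyl-5βH-bicyclo[5.3.0]dec-8-ene-2α,4α,6β,10β-tetraol | CC1=C[C@@H](O)[C@@]2(C)[C@H](O)C[C@@](O)(C(C)C)[C@@H]2[C@@H](O)C1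
F11 | step 15 | O2,O4-cyclic phenylboronate of F10 | CC1=C[C@@H](O)[C@@]2(C)[C@H](O3)C[C@@](OB3c4ccccc4)(C(C)C)[C@@H]2[C@@H](O)C1
F12 | step 15 | 6β,10β-bis-angelate of F11 | CC1=C[C@@H](OC(=O)/C(C)=C\C)[C@@]2(C)[C@H](O3)C[C@@](OB3c4ccccc4)(C(C)C)[C@@H]2[C@@H](OC(=O)/C(C)=C\C)C1
F13 | step 7 | methyl 4-(tert-butyldimethylsilyloxy)-2-diazo-3-hydroxybutanoate (racemic) | COC(=O)C(=[N+]=[N-])C(O)CO[Si](C)(C)C(C)(C)C
A1 | alternative 1 | trans-fused 2α-(tert-butyldimethylsilyloxy)-4α-hydroxy-4β-isopropyl-1α,8-dimethyl-10β-(triethylsilyloxy)bicyclo[5.3.0]decan-6-one | O=C1C[C@H](C)C[C@@H](O[Si](CC)(CC)CC)[C@@]2(C)[C@H](O[Si](C)(C)C(C)(C)C)C[C@@](O)(C(C)C)[C@H]12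
A2 | alternative 2 | trans-fused 2α-(tert-butyldimethylsilyloxy)-4α-hydroxy-4β-isopropyl-6β-(4-methoxybenzyloxy)-1α,8-dimethylbicyclo[5.3.0]dec-8-en-10-one | COc1ccc(CO[C@H]2CC(C)=CC(=O)[C@@]3(C)[C@H](O[Si](C)(C)C(C)(C)C)C[C@@](O)(C(C)C)[C@H]23)cc1
A3 | alternative 3 | bis(1,3-dithiane) of trans-fused 2α-(tert-butyldimethylsilyloxy)-4β-isopropyl-1α-methyl-8-methylene-4α-(trimethylsilyloxy)bicyclo[5.3.0]decane-6,10-dione | C=C1CC2(SCCCS2)[C@H]3[C@](O[Si](C)(C)C)(C(C)C)C[C@@H](O[Si](C)(C)C(C)(C)C)[C@]3(C)C4(SCCCS4)C1
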